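Hours are the unit in which these flasks part.

| flask | starting material | coupling partner | remark | time |
|---|---|---|---|---|
| theta | 10 mM | 10 mM | run made earlier |  |
| eta | 6.7 mM | 10 mM | run made earlier |  |
| alpha | 15 mM | 10 mM | run made earlier |  |
| beta | 10 mM | 20 mM | run made earlier |  |
| autumn | 10 mM (fed, over 6.0 h) | 10.0 mM | all else is in the flask from the start; the feed brings no volume worth counting | 15 h |
| summer | 10 mM | 10.0 mM | everything together at the start | 15 h |
| dawn | 10 mM | 10.0 mM (fed, over 6.0 h) | all else is in the flask from the start; the feed brings no volume worth counting | 15 h |

| run | time / h | mono adduct / % | bis adduct / % |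
|---|---|---|---|
| theta | 0.667 | 7.8 | 1.0 |
| theta | 1.50 | 11.2 | 2.5 |
| theta | 4.00 | 14.2 | 4.6 |
| theta | 10.0 | 15.1 | 5.5 |
| eta | 2.50 | 13.9 | 4.3 |
| eta | 5.00 | 15.9 | 6.8 |
| eta | 6.00 | 16.1 | 6.1 |
| eta | 10.0 | 16.3 | 7.4 |
| alpha | 0.667 | 7.4 | 0.7 |
| alpha | 1.50 | 10.3 | 2.3 |
| alpha | 4.00 | 13.1 | 3.7 |
| alpha | 10.0 | 13.0 | 3.8 |
| beta | 0.667 | 12.1 | 2.8 |
| beta | 1.50 | 16.0 | 5.6 |
| beta | 4.00 | 17.7 | 9.4 |
| beta | 10.0 | 18.3 | 11.6 |

(scatter of a reading: 0.3 percentage points)

- the flask with the highest share of mono adduct in mono adduct plus bis adduct ("all alike" if they lie within 1.5 percentage points) (autumn / summer / dawn / all alike)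
- share of mono adduct in mono adduct plus bis adduct at the end, autumn
- share of mono adduct in mono adduct plus bis adduct at the end, summer
- share of mono adduct in mono adduct plus bis adduct at the end, dawn

- the earlier runs were read with a standard deviation of 0.3 percentage points

The theta run stalls: mono adduct stands at 14.2% after 4.00 h and at 15.1% after 10.0 h. Two chemists read this stall differently. The first holds that the reaction is shut down by something other than a shortage of coupling partner.

The second counts the coupling partner found in the two products that were read, with bis adduct counted double. The last reading of theta shows 2.61 mM, and the last reading of beta, with twice the charge of partner, shows 4.15 mM. That is a factor of only 1.59, so she reads a partner that spends itself faster the more of it stands in the flask.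

Her measure is the working time, the last counted uptake of theta divided by its counted rate of uptake up to the first reading: 1.78 h. This is shorter than the feed of 6.0 h. So in autumn, with the partner charged at the start, about 29.7% of the starting material has come in by the end of that time. She expects autumn to convert least and to keep the highest share of mono adduct, dawn, with its partner fed in thinly, to keep the lowest, and summer to repeat the 73.3% of theta's last reading.

The forecast, from the first chemist, puts dawn highest: autumn 63% (55% to 70%), summer 73% (71% to 75%), dawn 81% (76% to 86%). For autumn its ground is “starting material stays low relative to mono, so bis is favoured”.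

The simulation gives 80.9% for autumn, 73.2% for summer and 65.8% for dawn, so autumn stands highest.

    starting material + coupling partner → mono adduct (k = 21.0 /M/h)
    starting material + coupling partner → other mono adduct (k = 28.0 /M/h)
    coupling partner + mono adduct → bis adduct (k = 30.0 /M/h)
    coupling partner + other mono adduct → bis adduct (k = 18.0 /M/h)
    2 coupling partner → homo dimer (k = 44.0 /M/h)
    coupling partner + mono adduct → over-reaction product (k = 1.80 /M/h)
    coupling partner → decomposed reagent (k = 0.100 /h)

The forecast's 73% holds for summer, the flask in which nothing is fed. In autumn, at 6.00 h, the coupling partner, the limiting reagent, is down to 3.75% of its charge, with starting material at 83.0% and 3.11 mM of homo dimer standing in the flask; that feed lasted 3.37 working times. A run of autumn fed over 1.80 h, which is 1.01 working times, still gives 79.7%.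

The earlier runs and the new flask are simulated with made-up constants, and the scatter is random.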